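**Plan**

- Retrosynthesis: the C3–aroyl bond is cut first (C3 vinyllithium plus a protected 2,4,5-trioxygenated benzaldehyde), the C6 methylene is taken back to a ketone, C8–CH3 and C7–prenyl are then cut together, ring B is opened at C1–C8 and C5–C6, and the two bridgehead prenyl bonds go last.
- Forward: the C1–C2–C3–C4–C5–C9 ring is the benzene ring of methyl 2,4,6-trihydroxybenzoate (the ester blocks C3). After C-diprenylation, ring B is closed onto it by a dearomative Michael–aldol annulation with 7-methyloct-6-en-2-ynal; oxidation, decarboxylation and O-methylation give the bicyclic enone. The C8/C7 groups and the C3 aroyl group are joined afterwards.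
- Enabling feature: ring B (C1–C8–C7–C6–C5–C9) holds the only non-bridgehead stereocentres, C7 and C8, on adjacent carbons. With a ketone at C6 they are the α- and β-carbon of one enone, C7=C8–C6=O, locked in the bicyclo[3.3.1] frame so that one face looks at the one-carbon bridge C9 and the other at the three-carbon bridge C2–C3–C4.
- Stereochemistry: C1 and C5 come from the chiral ammonium ion pair in the annulation; C8 and C7 from methyl and prenyl entering the enone on the C9 face. Every other centre made on the way (the C6 carbinols, the benzylic carbinol) is removed again.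

Key step: step 8

Remark: numbering follows the bicyclo[3.3.1]nonane core of the target (C1, C5 bridgeheads, C9 bridging ketone); enols are drawn as one tautomer; seen from the face of ring B away from C2–C3–C4, C9→C1→C8→C7→C6→C5 runs anticlockwise.
Assumption: the cinchonidinium catalyst of step 4 is taken to favour the enantiomer drawn; if its sense is opposite, the pseudoenantiomeric cinchoninium salt is used.
Assumption: O-methylation in step 7 is taken to give the C4 ether; the C2 regioisomer, if formed, would serve equally, since the ether is cleaved to the same enol in step 15.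

**Step 1**
Reactants: 1 5-bromo-2-methylpent-2-ene
Product: 2 6-methylhept-5-en-1-yne
Conditions: LiC≡CH·H2NCH2CH2NH2, DMSO, 10 °C → rt
Reagents that add atoms: lithium acetylide ethylenediamine complex, [Li+].[C-]#C.NCCN
Why: SN2 alkylation of an acetylide by an unhindered primary bromide in DMSO is a standard terminal-alkyne synthesis; no stereocentre is formed.

**Step 2**
Reactants: 2 6-methylhept-5-en-1-yne
Product: 4 7-methyloct-6-en-2-ynal, via lithium alkynide 3 (not isolated)
Conditions: n-BuLi, THF, −78 °C; DMF, −78 → 0 °C; inverse quench into cold aq. AcOH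
Reagents that add atoms: N,N-dimethylformamide, CN(C)C=O
Why: Formylation of a lithium acetylide with DMF followed by an acidic inverse quench is the routine route to alk-2-ynals; no stereocentre is formed.

**Step 3**
Reactants: 5 methyl 2,4,6-trihydroxybenzoate; 6 prenyl bromide (2.1 equiv)
Product: 7 methyl 2,4,6-trihydroxy-3,5-bis(3-methylbut-2-enyl)benzoate
Conditions: NaOMe, MeOH, 0 °C → rt
Reagents that add atoms: none
Why: C-alkylation of the ambident phloroglucinolate in a protic medium (the classical C-prenylation of acylphloroglucinols) places the two prenyl groups on the only free ring carbons, the ester occupying the third; no stereocentre is formed.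

**Step 4**
Reactants: 7 methyl 2,4,6-trihydroxy-3,5-bis(3-methylbut-2-enyl)benzoate; 4 7-methyloct-6-en-2-ynal
Product: 9 methyl 4,6-dihydroxy-1,5-bis(3-methylbut-2-enyl)-8-(4-methylpent-3-enyl)-2,9-dioxobicyclo[3.3.1]nona-3,7-diene-3-carboxylate (bridgeheads as in the target; C6 carbinol unassigned), via Michael adduct 8 (not isolated)
Conditions: O-allyl-N-(9-anthracenylmethyl)cinchonidinium bromide (20 mol %), Cs2CO3, 4 Å MS, CH2Cl2, −40 → 0 °C; then AcOH
Reagents that add atoms: none
Why: Proposed new method: the caesium phenolate of 7, held as a chiral ion pair with the cinchonidinium cation, should attack the sp β-carbon of ynal 4 through one of its two homotopic prenyl-bearing ring carbons (dearomative Michael addition, C1–C8), protonation of the allenolate giving (Z)-enal 8, in which the remaining prenyl-bearing enolate carbon closes onto the aldehyde (6-(enolendo)-exo-trig aldol, C5–C6) while the acidic ring A β-keto ester keeps the product as a stabilised enolate and so disfavours retro-aldol; the catalyst's choice between the enantiotopic faces of the attacking carbon sets C1 and, through the bridge, C5, the C6 carbinol configuration being immaterial; the closest known reaction type is the phase-transfer-catalysed enantioselective alkylative dearomatisation–annulation of 3,5-diprenylated acylphloroglucinols with enal bis-electrophiles that ends in an aldol closure, here extended from an enal to an ynal acceptor.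

**Step 5**
Reactants: 9 bicyclic ketol
Product: 10 methyl 4-hydroxy-1,5-bis(3-methylbut-2-enyl)-8-(4-methylpent-3-enyl)-2,6,9-trioxobicyclo[3.3.1]nona-3,7-diene-3-carboxylate
Conditions: Dess–Martin periodinane, CH2Cl2, 0 °C → rt
Reagents that add atoms: none
Why: Dess–Martin oxidation of the allylic C6 carbinol gives the C7=C8–C6=O enone without touching the trisubstituted alkenes or the fully substituted ring A enol; the C6 stereocentre is erased.

**Step 6**
Reactants: 10 bicyclic enone ester
Product: 11 4-hydroxy-1,5-bis(3-methylbut-2-enyl)-8-(4-methylpent-3-enyl)bicyclo[3.3.1]nona-3,7-diene-2,6,9-trione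
Conditions: LiCl, DMSO, 120 °C; cold dil. aq. HCl work-up
Reagents that add atoms: none
Why: Krapcho dealkoxycarbonylation, in which chloride demethylates the ester and the diketo carboxylate loses CO2 to the stabilised ring A enolate under non-hydrolytic conditions that spare the nucleophile-sensitive carbonyls around C5; no stereocentre changes.

**Step 7**
Reactants: 11 bicyclic enone dione
Product: 12 4-methoxy-1,5-bis(3-methylbut-2-enyl)-8-(4-methylpent-3-enyl)bicyclo[3.3.1]nona-3,7-diene-2,6,9-trione
Conditions: HC(OMe)3, p-TsOH·H2O (cat.), MeOH, 40 °C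
Reagents that add atoms: trimethyl orthoformate, COC(OC)OC
Why: Acid-catalysed enol etherification of a cyclic 1,3-dione with an orthoformate (the usual O-methylation of bicyclic PPAP triones) under equilibrating conditions, expected to leave the free carbonyl at C2 next to the less acylated bridgehead C1; no stereocentre changes.

**Step 8**
Reactants: 12 bicyclic enone methyl enol ether; 6 prenyl bromide
Product: 14 4-methoxy-8-methyl-1,5,7-tris(3-methylbut-2-enyl)-8-(4-methylpent-3-enyl)bicyclo[3.3.1]non-3-ene-2,6,9-trione (C8 methyl and C7 prenyl both on the C9 face), via lithium enolate 13 (not isolated)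
Conditions: Me2CuLi (from MeLi and CuI), Et2O, −30 → 0 °C; then 6, HMPA–THF, −20 °C → rt; aq. NH4Cl–NH3
Reagents that add atoms: lithium dimethylcuprate, [Li+].C[Cu-]C
Why: Me2CuLi π-complexes the C7=C8–C6=O enone of ring B and transfers methyl to C8 (β-adduct of trivalent copper, then reductive elimination), leaving lithium enolate 13, which is C-allylated at C7 by prenyl bromide once HMPA loosens the aggregate. The closest known reaction type is cuprate conjugate addition to β,β-disubstituted cyclohexenones with in situ enolate alkylation (vicinal difunctionalisation); two C–C bonds form and no ring closes. C8 is set by axial, chair-forming delivery of methyl on the face that carries only the one-carbon bridge C9, the other face being covered by the C2–C3–C4 bridge, so the homoprenyl chain ends equatorial. C7 is set by attack of the halide on the same exo face of the enolate, and because C7–H stays enolisable next to C6=O, the exo (equatorial) prenyl epimer is also the one favoured on base equilibration. The step needs chemoselectivity for the ring B enone, secured because the ring A vinylogous ester is deactivated by its methoxy donor, the C9 ketone sits between two quaternary carbons and cuprates do not add 1,2; it also needs C- over O-alkylation, favoured by the soft allylic bromide.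

**Step 9**
Reactants: 14 C6-oxo bicycle
Product: 15 6-hydroxy-4-methoxy-8-methyl-1,5,7-tris(3-methylbut-2-enyl)-8-(4-methylpent-3-enyl)bicyclo[3.3.1]non-3-ene-2,9-dione (C6 carbinol unassigned)
Conditions: NaBH4, CeCl3·7H2O, MeOH–THF, −40 °C; AcOH quench
Reagents that add atoms: none
Why: Luche reduction at low temperature delivers hydride to the C6 ketone, the only carbonyl that is neither a vinylogous ester nor buried between two quaternary bridgeheads, and the cerium-bound, acid-quenched alkoxide is kept from retro-aldol cleavage of C5–C6; the new C6 centre is inconsequential.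

**Step 10**
Reactants: 15 C6 carbinol
Product: 16 O-phenyl thionocarbonate of 15 (at the C6 oxygen)
Conditions: PhOC(S)Cl, pyridine, 4-(dimethylamino)pyridine (cat.), CH2Cl2, rt
Reagents that add atoms: O-phenyl chlorothionoformate, S=C(Cl)Oc1ccccc1
Why: Acylation of the secondary alcohol under amine catalysis gives the Barton–McCombie substrate without ever generating the free C6 alkoxide, which would fragment by retro-aldol; no stereocentre changes.

**Step 11**
Reactants: 16 C6 thionocarbonate
Product: 17 4-methoxy-8-methyl-1,5,7-tris(3-methylbut-2-enyl)-8-(4-methylpent-3-enyl)bicyclo[3.3.1]non-3-ene-2,9-dione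
Conditions: Bu3SnH (3 equiv, 0.3 M), AIBN (cat.), toluene, 90 °C
Reagents that add atoms: none
Why: Barton–McCombie deoxygenation (stannyl radical addition to C=S, β-scission to the secondary C6 radical, hydrogen transfer from Bu3SnH), the side-chain alkenes being placed only for slow 4-exo or 6-exo capture, which the concentrated stannane outruns; the C6 centre disappears and C7 is untouched.

**Step 12**
Reactants: 18 2,4,5-trihydroxybenzaldehyde
Product: 19 2,4,5-tris(methoxymethoxy)benzaldehyde
Conditions: MOMCl, i-Pr2NEt, CH2Cl2, 0 → 40 °C, argon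
Reagents that add atoms: chloromethyl methyl ether, COCCl
Why: O-alkylation of the three phenols with MOMCl and Hünig's base gives acetal ethers that withstand organolithiums, base and hot LiCl; no stereocentre is formed.

**Step 13**
Reactants: 17 deoxygenated bicycle; 19 2,4,5-tris(methoxymethoxy)benzaldehyde
Product: 21 3-{hydroxy[2,4,5-tris(methoxymethoxy)phenyl]methyl} derivative of 17 (carbinol centre unassigned), via C3 vinyllithium 20 (not isolated)
Conditions: LiN(i-Pr)2, THF, −78 °C; 19, −78 °C; AcOH
Reagents that add atoms: none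
Why: C3–H of the vinylogous ester is the only acidic C–H left (C1 and C5 quaternary, C6 deoxygenated), so amide-base α-lithiation of the β-alkoxy enone (as used for C3 acylation of PPAP methyl enol ethers) gives vinyllithium 20, which adds to aldehyde 19; the carbinol centre forms unselectively and is erased in step 14.

**Step 14**
Reactants: 21 C3 carbinol
Product: 22 4-methoxy-8-methyl-1,5,7-tris(3-methylbut-2-enyl)-8-(4-methylpent-3-enyl)-3-[2,4,5-tris(methoxymethoxy)benzoyl]bicyclo[3.3.1]non-3-ene-2,9-dione
Conditions: Dess–Martin periodinane, CH2Cl2, 0 °C → rt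
Reagents that add atoms: none
Why: Dess–Martin oxidation of the allylic, benzylic carbinol gives the aryl ketone under conditions harmless to MOM ethers and prenyl groups; the carbinol centre is removed.

**Step 15**
Reactants: 22 O-methyl, tris-MOM precursor
Product: 23 4-hydroxy-8-methyl-1,5,7-tris(3-methylbut-2-enyl)-8-(4-methylpent-3-enyl)-3-[2,4,5-tris(methoxymethoxy)benzoyl]bicyclo[3.3.1]non-3-ene-2,9-dione
Conditions: LiCl, DMSO, 120 °C; cold dil. aq. HCl work-up
Reagents that add atoms: none
Why: SN2 demethylation of the doubly activated vinylogous ester by chloride in hot DMSO (the standard unmasking of PPAP methyl enol ethers) frees the triketone enol while the MOM ethers still keep the 2'-oxygen from cyclising onto C4; no stereocentre changes.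

**Step 16**
Reactants: 23 tris-MOM derivative of the target
Product: 24 target
Conditions: HCl (2 M aq., few equiv), MeOH, rt, degassed, argon
Reagents that add atoms: none
Why: Acid-catalysed methanolysis of the three aryl MOM acetals under conditions too mild for prenyl protonation or xanthone-type cyclodehydration releases the triphenol; no stereocentre changes.

**Compound list**

1 | 5-bromo-2-methylpent-2-ene | CC(C)=CCCBr | starting material
2 | 6-methylhept-5-en-1-yne | CC(C)=CCCC#C | intermediate
3 | lithium 6-methylhept-5-en-1-yn-1-ide (not isolated) | [Li+].[C-]#CCCC=C(C)C | intermediate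
4 | 7-methyloct-6-en-2-ynal | CC(C)=CCCC#CC=O | intermediate
5 | methyl 2,4,6-trihydroxybenzoate | COC(=O)c1c(O)cc(O)cc1O | starting material
6 | prenyl bromide (1-bromo-3-methylbut-2-ene) | CC(C)=CCBr | starting material
7 | methyl 2,4,6-trihydroxy-3,5-bis(3-methylbut-2-enyl)benzoate | COC(=O)c1c(O)c(CC=C(C)C)c(O)c(CC=C(C)C)c1O | intermediate
8 | methyl 2,4-dihydroxy-3,5-bis(3-methylbut-2-enyl)-5-[(2Z)-7-methyl-1-oxoocta-2,6-dien-3-yl]-6-oxocyclohexa-1,3-diene-1-carboxylate (not isolated) | O=C/C=C(/CCC=C(C)C)[C@]1(CC=C(C)C)C(=O)C(C(=O)OC)=C(O)C(CC=C(C)C)=C1O | intermediate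
9 | methyl 4,6-dihydroxy-1,5-bis(3-methylbut-2-enyl)-8-(4-methylpent-3-enyl)-2,9-dioxobicyclo[3.3.1]nona-3,7-diene-3-carboxylate, C6 unassigned | CC(C)=CCCC1=CC(O)[C@]2(CC=C(C)C)C(=O)[C@@]1(CC=C(C)C)C(=O)C(C(=O)OC)=C2O | intermediate
10 | methyl 4-hydroxy-1,5-bis(3-methylbut-2-enyl)-8-(4-methylpent-3-enyl)-2,6,9-trioxobicyclo[3.3.1]nona-3,7-diene-3-carboxylate | CC(C)=CCCC1=CC(=O)[C@]2(CC=C(C)C)C(=O)[C@@]1(CC=C(C)C)C(=O)C(C(=O)OC)=C2O | intermediate
11 | 4-hydroxy-1,5-bis(3-methylbut-2-enyl)-8-(4-methylpent-3-enyl)bicyclo[3.3.1]nona-3,7-diene-2,6,9-trione | CC(C)=CCCC1=CC(=O)[C@]2(CC=C(C)C)C(=O)[C@@]1(CC=C(C)C)C(=O)C=C2O | intermediate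
12 | 4-methoxy-1,5-bis(3-methylbut-2-enyl)-8-(4-methylpent-3-enyl)bicyclo[3.3.1]nona-3,7-diene-2,6,9-trione (key-step precursor) | CC(C)=CCCC1=CC(=O)[C@]2(CC=C(C)C)C(=O)[C@@]1(CC=C(C)C)C(=O)C=C2OC | intermediate
13 | lithium 4-methoxy-8-methyl-1,5-bis(3-methylbut-2-enyl)-8-(4-methylpent-3-enyl)-2,9-dioxobicyclo[3.3.1]nona-3,6-dien-6-olate (not isolated) | CC(C)=CCC[C@@]1(C)C=C([O-])[C@]2(CC=C(C)C)C(=O)[C@@]1(CC=C(C)C)C(=O)C=C2OC.[Li+] | intermediate
14 | 4-methoxy-8-methyl-1,5,7-tris(3-methylbut-2-enyl)-8-(4-methylpent-3-enyl)bicyclo[3.3.1]non-3-ene-2,6,9-trione, 7-exo-prenyl, 8-exo-methyl (key-step product) | CC(C)=CCC[C@@]1(C)[C@H](CC=C(C)C)C(=O)[C@]2(CC=C(C)C)C(=O)[C@@]1(CC=C(C)C)C(=O)C=C2OC | intermediate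
15 | 6-hydroxy-4-methoxy-8-methyl-1,5,7-tris(3-methylbut-2-enyl)-8-(4-methylpent-3-enyl)bicyclo[3.3.1]non-3-ene-2,9-dione, C6 unassigned | CC(C)=CCC[C@@]1(C)[C@H](CC=C(C)C)C(O)[C@]2(CC=C(C)C)C(=O)[C@@]1(CC=C(C)C)C(=O)C=C2OC | intermediate
16 | O-phenyl thionocarbonate of 15 at the C6 oxygen | CC(C)=CCC[C@@]1(C)[C@H](CC=C(C)C)C(OC(=S)Oc3ccccc3)[C@]2(CC=C(C)C)C(=O)[C@@]1(CC=C(C)C)C(=O)C=C2OC | intermediate
17 | 4-methoxy-8-methyl-1,5,7-tris(3-methylbut-2-enyl)-8-(4-methylpent-3-enyl)bicyclo[3.3.1]non-3-ene-2,9-dione | CC(C)=CCC[C@@]1(C)[C@H](CC=C(C)C)C[C@]2(CC=C(C)C)C(=O)[C@@]1(CC=C(C)C)C(=O)C=C2OC | intermediate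
18 | 2,4,5-trihydroxybenzaldehyde | O=Cc1cc(O)c(O)cc1O | starting material
19 | 2,4,5-tris(methoxymethoxy)benzaldehyde | O=Cc1cc(OCOC)c(OCOC)cc1OCOC | intermediate
20 | C3-lithio derivative of 17 (not isolated) | CC(C)=CCC[C@@]1(C)[C@H](CC=C(C)C)C[C@]2(CC=C(C)C)C(=O)[C@@]1(CC=C(C)C)C(=O)C([Li])=C2OC | intermediate
21 | 3-{hydroxy[2,4,5-tris(methoxymethoxy)phenyl]methyl} derivative of 17, carbinol centre unassigned | CC(C)=CCC[C@@]1(C)[C@H](CC=C(C)C)C[C@]2(CC=C(C)C)C(=O)[C@@]1(CC=C(C)C)C(=O)C(C(O)c3cc(OCOC)c(OCOC)cc3OCOC)=C2OC | intermediate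
22 | 3-[2,4,5-tris(methoxymethoxy)benzoyl] derivative of 17 | CC(C)=CCC[C@@]1(C)[C@H](CC=C(C)C)C[C@]2(CC=C(C)C)C(=O)[C@@]1(CC=C(C)C)C(=O)C(C(=O)c3cc(OCOC)c(OCOC)cc3OCOC)=C2OC | intermediate
23 | tris(methoxymethyl) ether of the target (free C4 enol) | CC(C)=CCC[C@@]1(C)[C@H](CC=C(C)C)C[C@]2(CC=C(C)C)C(=O)[C@@]1(CC=C(C)C)C(=O)C(C(=O)c3cc(OCOC)c(OCOC)cc3OCOC)=C2O | intermediate
24 | target | CC(C)=CCC[C@@]1(C)[C@H](CC=C(C)C)C[C@]2(CC=C(C)C)C(=O)[C@@]1(CC=C(C)C)C(=O)C(C(=O)c1cc(O)c(O)cc1O)=C2O | target

**Count**

Total steps: 16. Longest linear sequence: 14 steps (1 → 2 → 4 → 9 → 10 → 11 → 12 → 14 → 15 → 16 → 17 → 21 → 22 → 23 → 24; steps 1, 2, 4–11 and 13–16).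

**Steps most likely to fail**

Step 4 (Proposed new method). The ynal may be taken up through a phenolate oxygen instead of a ring carbon, the enal of 8 may close onto an enol oxygen (lactol) instead of C5, or the catalyst may discriminate the two enantiotopic faces of the attacking ring carbon poorly. The fallback uses known chemistry and sets out from 1 and 7. Bromide 1 is converted with Mg into 4-methylpent-3-enylmagnesium bromide F1, which adds to 3-(dimethylamino)acrolein and gives, after acidic work-up, (2E)-7-methylocta-2,6-dienal F2. Arene 7 and F2 are then joined under the same phase-transfer conditions by the Michael–aldol annulation known for 2-substituted cyclic 1,3-diones and enals, giving the saturated bicyclic ketol F3. Dess–Martin oxidation gives the C6 ketone F4, and IBX dehydrogenation (DMSO, 70 °C) introduces C7=C8. The fallback comes back to the route at 10.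

Step 8. Methyl transfer to C8 may be too slow because this β-carbon is flanked by the quaternary C1, so that the enone is recovered or merely reduced. The fallback sets out from 11, whose acidic ring A enol can be carried as an enolate that resists dissolving-metal reduction. Corey–Chaykovsky cyclopropanation with Me3S(O)I and NaH (one extra equivalent for the enol) in DMSO should add CH2 across C7=C8 on the C9 face and give, after acidification, the cyclopropyl ketone F5. The enol is deprotonated with LiN(SiMe3)2, and lithium (2.2 equiv) in liquid NH3–THF with t-BuOH (1 equiv) at −78 °C then cleaves the exocyclic C7–CH2 bond, the one that overlaps the C6 carbonyl π system. This leaves the C8 methyl group and the dilithium dienolate F6. Prenyl bromide 6 alkylates its more basic C6 enolate at C7 from the C9 face, and NH4Cl work-up gives the enol trione F7. O-Methylation with HC(OMe)3 and p-TsOH·H2O in MeOH, as in step 7, completes the detour. The fallback comes back to the route at 14.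

Step 9. Once the C6 oxygen carries negative charge, the C5–C6 bond can open by retro-aldol, because C5 is a highly stabilised leaving carbanion; hydride may also attack C9 or C2. The fallback sets out from 14. Condensation with TsNHNH2 gives the C6 tosylhydrazone F8; reduction with catecholborane and decomposition with NaOAc·3H2O (Kabalka variant of the Caglioti reduction) gives the methylene compound directly. The fallback comes back to the route at 17, bypassing 15 and 16.

**Further compounds**

F1 | step 4 | 4-methylpent-3-enylmagnesium bromide | CC(C)=CCC[Mg]Br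
F2 | step 4 | (2E)-7-methylocta-2,6-dienal | CC(C)=CCC/C=C/C=O
F3 | step 4 | methyl 4,6-dihydroxy-1,5-bis(3-methylbut-2-enyl)-8-(4-methylpent-3-enyl)-2,9-dioxobicyclo[3.3.1]non-3-ene-3-carboxylate (C6, C8 unassigned) | CC(C)=CCCC1CC(O)[C@]2(CC=C(C)C)C(=O)[C@@]1(CC=C(C)C)C(=O)C(C(=O)OC)=C2O
F4 | step 4 | methyl 4-hydroxy-1,5-bis(3-methylbut-2-enyl)-8-(4-methylpent-3-enyl)-2,6,9-trioxobicyclo[3.3.1]non-3-ene-3-carboxylate (C8 unassigned) | CC(C)=CCCC1CC(=O)[C@]2(CC=C(C)C)C(=O)[C@@]1(CC=C(C)C)C(=O)C(C(=O)OC)=C2O
F5 | step 8 | 7,8-methano adduct of 11 (cyclopropane CH2 on the C9 face, ring A as the free enol) | CC(C)=CCC[C@@]1(C3)[C@H]3C(=O)[C@]2(CC=C(C)C)C(=O)[C@@]1(CC=C(C)C)C(=O)C=C2O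
F6 | step 8 | dilithium 8-methyl-1,5-bis(3-methylbut-2-enyl)-8-(4-methylpent-3-enyl)-2,9-dioxobicyclo[3.3.1]nona-3,6-diene-4,6-bis(olate) | CC(C)=CCC[C@@]1(C)C=C([O-])[C@]2(CC=C(C)C)C(=O)[C@@]1(CC=C(C)C)C(=O)C=C2[O-].[Li+].[Li+]
F7 | step 8 | 4-hydroxy-8-methyl-1,5,7-tris(3-methylbut-2-enyl)-8-(4-methylpent-3-enyl)bicyclo[3.3.1]non-3-ene-2,6,9-trione | CC(C)=CCC[C@@]1(C)[C@H](CC=C(C)C)C(=O)[C@]2(CC=C(C)C)C(=O)[C@@]1(CC=C(C)C)C(=O)C=C2O
F8 | step 9 | C6 p-toluenesulfonylhydrazone of 14 | CC(C)=CCC[C@@]1(C)[C@H](CC=C(C)C)C(=NNS(=O)(=O)c3ccc(C)cc3)[C@]2(CC=C(C)C)C(=O)[C@@]1(CC=C(C)C)C(=O)C=C2OC
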